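Readings and results were generated by integration on assumed constants, noise included.

1. The question is how target stands to isomer of the product in the flask, early and late.

| flask | starting material | protic impurity | remark | time |
|---|---|---|---|---|
| Friday's | 0.034 M | 5 mM | run made earlier |  |
| Thursday's | 0.075 M | 5 mM | run made earlier |  |
| Sunday's | 0.050 M | 2.5 mM | run made earlier |  |
| flask | 0.050 M | 5.00 mM |  | 6.0 h |

- Friday's (time / h: target / %, isomer of the product / %): 1.00: 10.2, 5.2; 2.00: 8.6, 7.6; 3.00: 9.3, 11.9; 4.00: 7.6, 12.6; 5.00: 8.1, 13.8; 6.00: 8.3, 17.0; 8.00: 7.4, 20.3
- Thursday's (time / h: target / %, isomer of the product / %): 1.00: 11.4, 4.9; 2.00: 10.8, 8.5; 3.00: 10.2, 11.9; 4.00: 9.0, 15.3; 5.00: 8.7, 17.1; 6.00: 7.3, 19.7; 8.00: 8.4, 25.3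
- Sunday's (time / h: target / %, isomer of the product / %): 0.667: 11.7, 3.4; 2.00: 10.6, 7.9; 3.00: 10.5, 11.3; 5.00: 10.2, 18.1; 8.00: 9.0, 24.0

(each reading ± 1 percentage point)

- what was read earlier has a scatter of 1 percentage point, one standard deviation
- steps under discussion: starting material <-> target; starting material <-> isomer of the product; starting material <-> third isomer; starting material + protic impurity -> quenched substrate; starting material <-> dormant form

- ratio of target to isomer of the product at 8.0 s
- ratio of target to isomer of the product at 6.0 h

2. The charges come first. In the flask, protic impurity is the limiting reagent of the quench. The quenched share, protic impurity charged over starting material charged, is 10.0% in the flask. It is 14.7% on Friday, 6.67% on Thursday and 5.00% on Sunday.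

3. Dividing the first target readings by the unquenched share gives 12.0%, 12.2% and 12.3% in those runs. At 6.00 h the ratio reads 0.488 on Friday and 0.371 on Thursday, so in these readings Friday's larger share does not carry the lower ratio. This reckoning therefore adds no correction for the charges.

4. Time moves the ratio: Thursday's ratio reads 0.857 at 3.00 h and 0.332 at 8.00 h. Sunday's first reading, at 0.667 h, comes before the first readings of the other runs but far later than 8.0 s, so the readings give no value for the early ratio.

5. The forecast gives 60 early and 0.44 late: “Quenching therefore scales both products and mostly cancels in the ratio.”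

6. The flask gives 48.1 and 0.479.

    starting material ⇌ target (K = 0.540, k = 0.00280 s⁻¹)
    starting material ⇌ isomer of the product (K = 2.90, k = 5.70 × 10⁻⁵ s⁻¹)
    starting material ⇌ third isomer (K = 2.40, k = 0.00280 s⁻¹)
    starting material + protic impurity → quenched substrate (k = 2.10 M⁻¹ s⁻¹)
    starting material ⇌ dormant form (K = 0.400, k = 0.0220 s⁻¹)

7. The flask holds 10.0% quenched substrate against a quenched share of 10.0%, and quenching makes no difference to the flask's late ratio. The neighbour, charged with 0.030 M of starting material, has a quenched share of 16.7% and holds 16.7% quenched substrate. Its ratios are 48.1 and 0.479. Its isomer of the product stands at 17.1% against 18.5% in the flask, which per unquenched share is 20.6% against 20.6%.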